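| setting | ochre | amber |
|---|---|---|
| first end groups | 1.4 M | 1.4 M |
| second end groups | 1.00 equiv | 1.01 equiv |
| protic impurity | 0.140 M | 0.140 M |
| time | 40 h | 40 h |

- which of the two ends with the longer chains by the average number of monomer units in a chain (unreacted monomers counted as chains of one) ("neither" if they lie within 10%) (ochre / amber / neither)
- average number of monomer units in a chain (unreacted monomers counted as chains of one) at the end, ochre
- average number of monomer units in a chain (unreacted monomers counted as chains of one) at the end, amber

- each molecule carries two end groups: a chain counts once for every two ends that are left, dead ends included; the units are half of the end groups of the two monomers charged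
- run time (ochre): 40 h

    first end groups + second end groups → links + by-product (k1 = 2.3 L mol⁻¹ h⁻¹)
    second end groups + protic impurity → quenched reagent (k2 = 0.34 L mol⁻¹ h⁻¹)
    second end groups → decomposed reagent (k3 = 0.29 h⁻¹)

A small charge of protic impurity, 0.140 M against 1.4 M of first end groups, looks like the threat to ochre. Ochre's ends are charged equally, so each lost second end group strands one first end group, and the average length is c(first end groups) at the start over c(first end groups) at the end. If each impurity molecule took one end, that gives 10.0.

But quenching, with a half-life of 15 h, is slower than decomposition at 2.4 h. Decomposition alone leaves hardly any second end groups after 16.7 half-lives, while linking slows as first end groups thin. So watch the break-even level, the c(first end groups) at which linking and decomposition use second end groups equally fast, 0.126 M. Dividing the rate laws removes second end groups: decomposed reagent equals this level times ln of c(first end groups) charged over c(first end groups) left. Quenched reagent equals the impurity charge times one minus the fraction of first end groups left, raised to 0.148.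

In ochre, those two losses sum to c(first end groups) at the end, which stands on both sides, so iterate. Putting in 0.140 M returns 0.331 M, more than went in. That returns 0.209 M. The rounds swing, so feed in their midpoint, which returns 0.238 M. The new midpoint, 0.254 M, gives ochre 5.52.

Amber's surplus is 0.0140 M, but a lower c(first end groups) raises decomposed reagent, so c(first end groups) falls by about 0.00935 M. Amber reaches 5.60, up 1.45%, less than the 10% margin.

The forecast gave 5.62 for ochre, 5.69 for amber, hence neither: “a roughly 1% change in chain length that is well inside the 10% margin”.

The simulation gives 5.62 for ochre and 5.69 for amber, so neither; my ochre value lies lower.

Take the neighbouring flask: amber's recipe with 0.56 M of first end groups, second end groups held in equivalents, and protic impurity still 0.140 M, now 0.250 equiv. The break-even level is now 22.5% of the first end groups charged, against 9.00% in amber. The same rounds, less its surplus, run 0.195 M, then 0.148 M. The midpoint returns 0.166 M, and the new midpoint is 0.169 M, a length of 3.28. That flask ends with 30% of its first end groups unbound and a length of 3.28.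

The rate constants come from no measurement; the run is a simulation.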